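## Retrosynthetic overview

- The strategy rests on ring B of the naphthoquinone (C4a, C5, C6, C7, C8, C8a). Its C6–C7 edge, carrying the C7 methyl, is a two-carbon unit that can be laid across C5 and C8 of an o-quinodimethane grown from the fully oxygenated ring A (C1–C4).
- Target ⇐ hydroxyquinone 26 ⇐ methoxyquinone 25 ⇐ 1,2,4-trimethoxynaphthalene 24 (acetylation, vinylogous-ester hydrolysis, cerium oxidation).
- 24 ⇐ nitro tetralol 19 by dehydration, radical removal of the nitro group and dehydrogenation; 19 ⇐ aldehyde 13 + (E)-1-nitropropene 17 by photoenolization/[4+2].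
- 13 ⇐ 2,4,5-trimethoxybenzaldehyde acetal by two directed ortho-metalations (isopropenyl at C3 by Negishi coupling, then hydrogenation; iodine at C6) and a B-alkyl Suzuki coupling; 17 ⇐ nitromethane + acetaldehyde.
- Ring order: ring A is bought; ring B is the only ring formed, in step 8.

Key step: step 8

Remark on numbering: bicyclic compounds carry the naphthoquinone numbering of the target (carbonyls C1/C4, acetoxy C2, isopropyl C3, methyl C7, side chain C8).

Assumption: the target is achiral, so 19–23 are racemic and their relative configuration is given only for bookkeeping; all stereocentres are erased in step 11.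

## Route

Step 1
Reactants: 1 2,4,5-trimethoxybenzaldehyde
Product: 2 1-(dimethoxymethyl)-2,4,5-trimethoxybenzene
Conditions: HC(OMe)3 (neat, excess), pTsOH·H2O (cat.), 40 °C; Et3N quench
Reagents that add atoms: trimethyl orthoformate, COC(OC)OC
Why: Acid-catalysed acetalisation, with the orthoformate as methoxy source and water scavenger, masks the aldehyde against n-BuLi and leaves only a weak ortho-directing group at C1.

Step 2
Reactants: 2 1-(dimethoxymethyl)-2,4,5-trimethoxybenzene; 3 2-bromopropene
Product: 6 1-(dimethoxymethyl)-2,4,5-trimethoxy-3-(prop-1-en-2-yl)benzene, via aryllithium 4 (not isolated), via arylzinc chloride 5 (not isolated)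
Conditions: n-BuLi, THF, 0 °C; ZnCl2, 0 °C → rt; 3, Pd(PPh3)4 (cat.), 55 °C
Reagents that add atoms: none
Why: Directed ortho-metalation should occur at C3, the only position flanked by two methoxy groups (C6–H has one methoxy and the weaker acetal director beside it, and 3,5-dimethoxybenzaldehyde acetals likewise metalate between the ethers); lithium-to-zinc exchange and Negishi coupling then place the isopropenyl group at this hindered site.

Step 3
Reactants: 6 1-(dimethoxymethyl)-2,4,5-trimethoxy-3-(prop-1-en-2-yl)benzene
Product: 7 1-(dimethoxymethyl)-2,4,5-trimethoxy-3-(propan-2-yl)benzene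
Conditions: H2 (1 atm), 10% Pd/C, EtOAc, Et3N (1%), rt
Reagents that add atoms: none
Why: Heterogeneous hydrogenation of a 1,1-disubstituted alkene; the acetal, kept slightly basic, and the arene are inert.

Step 4
Reactants: 7 1-(dimethoxymethyl)-2,4,5-trimethoxy-3-(propan-2-yl)benzene
Product: 9 1-(dimethoxymethyl)-2-iodo-3,4,6-trimethoxy-5-(propan-2-yl)benzene, via aryllithium 8 (not isolated)
Conditions: n-BuLi, THF, 0 °C; I2, −78 °C → rt; aq. Na2S2O3/NaHCO3
Reagents that add atoms: iodine, II
Why: With C3 blocked, the only ring hydrogen left is C6–H between the acetal and the C5 methoxy group, so directed ortho-metalation and iodine quench have no regiochemical choice.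

Step 5
Reactants: 9 1-(dimethoxymethyl)-2-iodo-3,4,6-trimethoxy-5-(propan-2-yl)benzene; 10 2-methylhexa-1,5-diene
Product: 13 2,4,5-trimethoxy-6-(5-methylhex-5-en-1-yl)-3-(propan-2-yl)benzaldehyde, via alkyldisiamylborane 11 (not isolated), via coupled acetal 12 (not isolated)
Conditions: BH3·SMe2, 2-methylbut-2-ene (2 equiv), THF, 0 °C, then 10 (excess over boron), 0 °C → rt; 9, PdCl2(dppf) (cat.), 3 M aq. NaOH, THF, 65 °C; then 2 M HCl, THF, rt
Reagents that add atoms: water, O
Why: Disiamylborane hydroborates the monosubstituted alkene of the diene in strong preference to the 1,1-disubstituted one (9-BBN reacts at least as fast with the latter and is therefore avoided); the primary alkyl group is then transferred in a B-alkyl Suzuki–Miyaura coupling while the aldehyde is still masked (a free aldehyde could be reduced by β-hydride transfer from a siamyl group), and the acidic work-up unmasks it.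

Step 6
Reactants: 14 nitromethane; 15 acetaldehyde
Product: 16 1-nitropropan-2-ol
Conditions: 14 (5 equiv), aq. NaOH (cat.), 0 °C → rt; AcOH quench
Reagents that add atoms: none
Why: Base-catalysed Henry (nitroaldol) addition, with excess nitromethane to suppress double addition; the single stereocentre forms racemic and is destroyed in step 7.

Step 7
Reactants: 16 1-nitropropan-2-ol
Product: 17 (E)-1-nitroprop-1-ene
Conditions: phthalic anhydride (1.3 equiv), 150–180 °C, reduced pressure, product distilled out
Reagents that add atoms: none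
Why: Dehydration of a β-nitro alcohol by phthalic anhydride with removal of the volatile nitroalkene, which should be obtained as the thermodynamically favoured E isomer.

Step 8
Reactants: 13 2,4,5-trimethoxy-6-(5-methylhex-5-en-1-yl)-3-(propan-2-yl)benzaldehyde; 17 (E)-1-nitroprop-1-ene
Product: 19 rac-(5S,6R,7S,8S)-1,2,4-trimethoxy-7-methyl-8-(4-methylpent-4-en-1-yl)-6-nitro-3-(propan-2-yl)-5,6,7,8-tetrahydronaphthalen-5-ol, via photodienol 18 (not isolated)
Conditions: hν (365 nm), 17 (3 equiv), degassed toluene (0.02 M in 13), rt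
Reagents that add atoms: none
Why: The excited aldehyde takes a hydrogen from the benzylic CH2 through a six-membered transition state, and the biradical relaxes to the long-lived dienol 18 with hydroxyl and chain both turned outward, a hydroxy-o-quinodimethane. The closest known reaction type is the photoenolization/Diels–Alder reaction of o-alkylbenzaldehydes, polymethoxylated o-ethylbenzaldehydes included, with electron-poor alkenes. Ring B (C4a, C5–C8, C8a) is closed by an intermolecular suprafacial [4+2] cycloaddition that forms C5–C6 and C7–C8 and restores the aromaticity of ring A. The C5/C8 cis relation follows from the out,out geometry of the dienol, the C6/C7 trans relation from the E geometry of 17, and the C5/C6 cis relation from endo placement of the nitro group (secondary overlap and an O–H···O2N hydrogen bond); all four centres are erased by step 11. The regiochemistry needs the methyl-bearing β-carbon of 17 to bond to C8, which is secured by the hydroxyl-polarised dienol (largest HOMO coefficient at the terminus remote from OH) meeting the nitroalkene LUMO (largest at the β-carbon). Benzylic hydrogen transfer must outrun abstraction from the ortho-methoxy group, and 17 must beat the unactivated tethered alkene; the six-membered transition state and an excess of the far more electrophilic dienophile, at a wavelength where 13 is expected to be the main absorber, should ensure both.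

Step 9
Reactants: 19 rac-(5S,6R,7S,8S)-1,2,4-trimethoxy-7-methyl-8-(4-methylpent-4-en-1-yl)-6-nitro-3-(propan-2-yl)-5,6,7,8-tetrahydronaphthalen-5-ol
Product: 21 rac-trans-1,2,4-trimethoxy-7-methyl-8-(4-methylpent-4-en-1-yl)-6-nitro-3-(propan-2-yl)-7,8-dihydronaphthalene, via mesylate 20 (not isolated)
Conditions: MsCl (1.5 equiv), Et3N (3 equiv), CH2Cl2, 0 °C → rt
Reagents that add atoms: none
Why: Mesylation followed by E1cB loss of mesylate from the acidic α-nitro C6–H (dehydration of a β-nitro alcohol) gives the conjugated nitroalkene; the C5 and C6 centres vanish and C7/C8 stay trans.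

Step 10
Reactants: 21 rac-trans-1,2,4-trimethoxy-7-methyl-8-(4-methylpent-4-en-1-yl)-6-nitro-3-(propan-2-yl)-7,8-dihydronaphthalene
Product: 23 rac-trans-1,2,4-trimethoxy-7-methyl-8-(4-methylpent-4-en-1-yl)-3-(propan-2-yl)-7,8-dihydronaphthalene, via nitro sulfide 22 (not isolated)
Conditions: PhSH (1.2 equiv), Et3N (cat.), benzene, rt; then Bu3SnH (2.5 equiv), AIBN (cat.), 80 °C
Reagents that add atoms: none
Why: Base-catalysed thia-Michael addition places a phenylthio group on C5; the tributyltin radical then cleaves the C6–NO2 bond and the C6 radical expels PhS• (radical β-elimination of a vicinal nitro sulfide), so the nitro group is replaced by hydrogen with the C5=C6 bond kept. Base alone could not remove the nitro group from 21, because no acidic hydrogen lies β to it.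

Step 11
Reactants: 23 rac-trans-1,2,4-trimethoxy-7-methyl-8-(4-methylpent-4-en-1-yl)-3-(propan-2-yl)-7,8-dihydronaphthalene
Product: 24 1,2,4-trimethoxy-7-methyl-8-(4-methylpent-4-en-1-yl)-3-(propan-2-yl)naphthalene
Conditions: DDQ (1.1 equiv), benzene, rt → 50 °C
Reagents that add atoms: none
Why: DDQ dehydrogenation: hydride abstraction from the allylic/benzylic C7–C8 unit and proton loss aromatise ring B and erase the last two stereocentres, while the isolated 1,1-disubstituted alkene should not react at this temperature.

Step 12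
Reactants: 24 1,2,4-trimethoxy-7-methyl-8-(4-methylpent-4-en-1-yl)-3-(propan-2-yl)naphthalene
Product: 25 2-methoxy-7-methyl-8-(4-methylpent-4-en-1-yl)-3-(propan-2-yl)naphthalene-1,4-dione
Conditions: (NH4)2Ce(NO3)6 (2.5 equiv), MeCN/H2O (2:1), 0 °C, 15 min
Reagents that add atoms: water, O
Why: Oxidative demethylation of the para-related C1/C4 methoxy groups gives the 1,4-quinone with the C2 methoxy kept as a vinylogous ester; any ortho-quinone isomer would converge on the same product in step 13.

Step 13
Reactants: 25 2-methoxy-7-methyl-8-(4-methylpent-4-en-1-yl)-3-(propan-2-yl)naphthalene-1,4-dione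
Product: 26 2-hydroxy-7-methyl-8-(4-methylpent-4-en-1-yl)-3-(propan-2-yl)naphthalene-1,4-dione
Conditions: 2 M aq. NaOH, MeOH/THF, 40 °C; then 1 M HCl
Reagents that add atoms: sodium hydroxide, [Na+].[OH-]
Why: Hydroxide adds to C2 and expels methoxide (addition–elimination on a vinylogous ester), giving the stable hydroxyquinone anion, which is protonated on work-up.

Step 14
Reactants: 26 2-hydroxy-7-methyl-8-(4-methylpent-4-en-1-yl)-3-(propan-2-yl)naphthalene-1,4-dione
Product: 27 acetylsalvipisone
Conditions: Ac2O (2 equiv), pyridine, DMAP (cat.), CH2Cl2, 0 °C → rt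
Reagents that add atoms: acetic anhydride, CC(=O)OC(C)=O
Why: O-Acetylation of the acidic enolic hydroxyl under nucleophilic catalysis; acylation on the C2 oxygen keeps the para-quinone.

## Compound list

1 | 2,4,5-trimethoxybenzaldehyde | COc1cc(OC)c(C=O)cc1OC | starting material
2 | 1-(dimethoxymethyl)-2,4,5-trimethoxybenzene | COC(OC)c1cc(OC)c(OC)cc1OC | intermediate
3 | 2-bromopropene | C=C(C)Br | starting material
4 | [3-(dimethoxymethyl)-2,5,6-trimethoxyphenyl]lithium | [Li]c1c(OC)c(C(OC)OC)cc(OC)c1OC | intermediate
5 | chloro[3-(dimethoxymethyl)-2,5,6-trimethoxyphenyl]zinc | Cl[Zn]c1c(OC)c(C(OC)OC)cc(OC)c1OC | intermediate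
6 | 1-(dimethoxymethyl)-2,4,5-trimethoxy-3-(prop-1-en-2-yl)benzene | C=C(C)c1c(OC)c(C(OC)OC)cc(OC)c1OC | intermediate
7 | 1-(dimethoxymethyl)-2,4,5-trimethoxy-3-(propan-2-yl)benzene | CC(C)c1c(OC)c(C(OC)OC)cc(OC)c1OC | intermediate
8 | [2-(dimethoxymethyl)-3,5,6-trimethoxy-4-(propan-2-yl)phenyl]lithium | [Li]c1c(C(OC)OC)c(OC)c(C(C)C)c(OC)c1OC | intermediate
9 | 1-(dimethoxymethyl)-2-iodo-3,4,6-trimethoxy-5-(propan-2-yl)benzene | COC(OC)c1c(I)c(OC)c(OC)c(C(C)C)c1OC | intermediate
10 | 2-methylhexa-1,5-diene | C=CCCC(C)=C | starting material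
11 | bis(3-methylbutan-2-yl)(5-methylhex-5-en-1-yl)borane (stereoisomer mixture at the two sec-alkyl groups) | C=C(C)CCCCB(C(C)C(C)C)C(C)C(C)C | intermediate
12 | 1-(dimethoxymethyl)-3,4,6-trimethoxy-2-(5-methylhex-5-en-1-yl)-5-(propan-2-yl)benzene | C=C(C)CCCCc1c(C(OC)OC)c(OC)c(C(C)C)c(OC)c1OC | intermediate
13 | 2,4,5-trimethoxy-6-(5-methylhex-5-en-1-yl)-3-(propan-2-yl)benzaldehyde | C=C(C)CCCCc1c(C=O)c(OC)c(C(C)C)c(OC)c1OC | intermediate
14 | nitromethane | C[N+](=O)[O-] | starting material
15 | acetaldehyde | CC=O | starting material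
16 | 1-nitropropan-2-ol (racemic) | CC(O)C[N+](=O)[O-] | intermediate
17 | (E)-1-nitroprop-1-ene | C/C=C/[N+](=O)[O-] | intermediate
18 | 6-(hydroxymethylidene)-1,3,4-trimethoxy-5-(5-methylhex-5-en-1-ylidene)-2-(propan-2-yl)cyclohexa-1,3-diene, hydroxyl and chain both turned outward | O/C=C1\C(OC)=C(C(C)C)C(OC)=C(OC)/C1=C\CCCC(C)=C | intermediate
19 | rac-(5S,6R,7S,8S)-1,2,4-trimethoxy-7-methyl-8-(4-methylpent-4-en-1-yl)-6-nitro-3-(propan-2-yl)-5,6,7,8-tetrahydronaphthalen-5-ol (5-OH/6-NO2 cis, 6-NO2/7-Me trans, 5-OH/8-chain cis) | C=C(C)CCC[C@H]1[C@H](C)[C@@H]([N+](=O)[O-])[C@@H](O)c2c(OC)c(C(C)C)c(OC)c(OC)c21 | intermediate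
20 | methanesulfonate of 19, same relative configuration, racemic | C=C(C)CCC[C@H]1[C@H](C)[C@@H]([N+](=O)[O-])[C@@H](OS(C)(=O)=O)c2c(OC)c(C(C)C)c(OC)c(OC)c21 | intermediate
21 | rac-trans-1,2,4-trimethoxy-7-methyl-8-(4-methylpent-4-en-1-yl)-6-nitro-3-(propan-2-yl)-7,8-dihydronaphthalene (C5=C6) | C=C(C)CCC[C@H]1[C@H](C)C([N+](=O)[O-])=Cc2c(OC)c(C(C)C)c(OC)c(OC)c21 | intermediate
22 | 1,2,4-trimethoxy-7-methyl-8-(4-methylpent-4-en-1-yl)-6-nitro-5-(phenylsulfanyl)-3-(propan-2-yl)-5,6,7,8-tetrahydronaphthalene, 7,8-trans, racemic, mixture of C5/C6 diastereomers | C=C(C)CCC[C@H]1[C@H](C)C([N+](=O)[O-])C(Sc3ccccc3)c2c(OC)c(C(C)C)c(OC)c(OC)c21 | intermediate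
23 | rac-trans-1,2,4-trimethoxy-7-methyl-8-(4-methylpent-4-en-1-yl)-3-(propan-2-yl)-7,8-dihydronaphthalene (C5=C6) | C=C(C)CCC[C@H]1[C@H](C)C=Cc2c(OC)c(C(C)C)c(OC)c(OC)c21 | intermediate
24 | 1,2,4-trimethoxy-7-methyl-8-(4-methylpent-4-en-1-yl)-3-(propan-2-yl)naphthalene | C=C(C)CCCc1c(C)ccc2c(OC)c(C(C)C)c(OC)c(OC)c12 | intermediate
25 | 2-methoxy-7-methyl-8-(4-methylpent-4-en-1-yl)-3-(propan-2-yl)naphthalene-1,4-dione | C=C(C)CCCc1c(C)ccc2c1C(=O)C(OC)=C(C(C)C)C2=O | intermediate
26 | 2-hydroxy-7-methyl-8-(4-methylpent-4-en-1-yl)-3-(propan-2-yl)naphthalene-1,4-dione | C=C(C)CCCc1c(C)ccc2c1C(=O)C(O)=C(C(C)C)C2=O | intermediate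
27 | acetylsalvipisone, 7-methyl-8-(4-methylpent-4-en-1-yl)-1,4-dioxo-3-(propan-2-yl)-1,4-dihydronaphthalen-2-yl acetate | C=C(C)CCCc1c(C)ccc2c1C(=O)C(OC(C)=O)=C(C(C)C)C2=O | target

## Step count and risks

Total step count: 14. Longest linear sequence: 12 steps (1 → 27 through steps 1–5 and 8–14); steps 6–7 supply the dienophile.

Steps most likely to fail:

1. Step 8. The nitroalkene may quench the excited aldehyde, isomerise or polymerise in the light, or the dienol may revert to 13 before it is trapped, so that conversion stalls. The fallback separates the photochemistry from the cycloaddition. It sets out from 13, which is irradiated alone (365 nm, dilute degassed benzene) so that dienol 18 closes by 4π-electrocyclisation to rac-trans-2,3,5-trimethoxy-8-(4-methylpent-4-en-1-yl)-4-(propan-2-yl)bicyclo[4.2.0]octa-1,3,5-trien-7-ol F1, which is isolated. F1 is then heated with 17 in toluene at 80–110 °C in the dark; conrotatory ring opening with outward rotation of the hydroxyl regenerates 18 thermally, and the cycloaddition comes back to the route at 19.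

2. Step 5. Transfer of the primary alkyl group from the bulky dialkyl(alkyl)borane to the di-ortho-substituted arylpalladium iodide may be slow, so that protodeiodination takes over, and minor hydroboration at the wrong alkene would carry an isomeric chain forward. The fallback replaces the borane by an organozinc reagent and sets out from 10. Hydroboration with disiamylborane as in step 5 gives 11, and NaOH/H2O2 oxidation gives 5-methylhex-5-en-1-ol F2, which can be purified from its regioisomer. I2/PPh3/imidazole converts it into 6-iodo-2-methylhex-1-ene F3, and zinc dust with LiCl in THF gives iodo(5-methylhex-5-en-1-yl)zinc F4. Negishi coupling of F4 with 9 (Pd(OAc)2, SPhos, THF, 50 °C) comes back to the route at 12, which the acidic work-up turns into 13.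

3. Step 10. The thia-Michael addition to the hindered, donor-conjugated nitroalkene may lie on the side of 21, leaving material that tin hydride reduces to the nitroalkane, and thiyl radicals may add to the terminal alkene. The fallback removes the nitro group before the dehydration and sets out from 19. Bu3SnH with AIBN in toluene at 110 °C (denitrohydrogenation of the secondary nitro group) gives rac-1,2,4-trimethoxy-7-methyl-8-(4-methylpent-4-en-1-yl)-3-(propan-2-yl)-5,6,7,8-tetrahydronaphthalen-5-ol F5. MsCl/Et3N then eliminates through its methanesulfonate F6 (not isolated) toward the only β-hydrogens, at C6, and comes back to the route at 23.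

## Further compounds

F1 | step 8 | rac-trans-2,3,5-trimethoxy-8-(4-methylpent-4-en-1-yl)-4-(propan-2-yl)bicyclo[4.2.0]octa-1,3,5-trien-7-ol | C=C(C)CCC[C@H]1[C@H](O)c2c(OC)c(C(C)C)c(OC)c(OC)c21
F2 | step 5 | 5-methylhex-5-en-1-ol | C=C(C)CCCCO
F3 | step 5 | 6-iodo-2-methylhex-1-ene | C=C(C)CCCCI
F4 | step 5 | iodo(5-methylhex-5-en-1-yl)zinc | C=C(C)CCCC[Zn]I
F5 | step 10 | rac-1,2,4-trimethoxy-7-methyl-8-(4-methylpent-4-en-1-yl)-3-(propan-2-yl)-5,6,7,8-tetrahydronaphthalen-5-ol (5-OH/8-chain cis, 7-Me trans to both) | C=C(C)CCC[C@H]1[C@H](C)C[C@@H](O)c2c(OC)c(C(C)C)c(OC)c(OC)c21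
F6 | step 10 | methanesulfonate of F5 | C=C(C)CCC[C@H]1[C@H](C)C[C@@H](OS(C)(=O)=O)c2c(OC)c(C(C)C)c(OC)c(OC)c21
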